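**Plan**

- Cuts: the C11'–C12' single bond between two sp2 carbons (C25 ring-A half + C15 ring-B half). The C25 half is cut at C11=C12 (C15 Wittig salt from β-ionone + C10 dial). The C15 half is cut at C7'–C8' (exocyclic enol triflate of dihydrocyclocitral + C4 enyne unit) and at the ring-B bond C1'–C6' (cation–olefin cyclisation of citronellal).
- Enabling feature: the C4 methylene of ring A (ring C1–C6) is allylic to C5=C6 and, through the seven chain C=C bonds, vinylogously α to a C12' aldehyde. Loss of one C4 proton moves all eight π bonds by one position. This creates the 4-ene/6-ylidene retro ring and puts an enolate oxygen on C12', which becomes the leaving group (triflate) for the C–C coupling and is lost in the same flask.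
- Forward order: ring B is closed first (step 2) and its chain grown from C7' to C11' (steps 3–7). Ring A is bought as β-ionone and its chain grown from C9 to C12' (steps 8–10). The halves are joined last (step 11), with no helper group left to remove.
- Stereochemistry: C5' (S) comes from (S)-citronellal and is never α to a carbonyl afterwards. 6'E comes from the enolate geometry in step 3, 8'E from syn carboalumination, 10'E from syn hydroboration. 6E to 13'E of the ring-A half come from the s-trans conformation of the all-E aldehyde during enolisation.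

Key step: step 11

Remark: carotenoid numbering is used (ring A C1–C6, chain C7–C15 and C15'–C7', ring B C1'–C6'); the target is read as (5'S,6E,6'E)-4,5'-retro-β,β-carotene with all chain double bonds E.

**Route**

Step 1
Reactants: 1 (S)-citronellal
Product: 2 (3S)-3,7-dimethylocta-1,6-dien-1-yl acetate (E/Z mixture)
Conditions: Ac2O, KOAc, Et3N, 120 °C
Reagents that add atoms: acetic anhydride, CC(=O)OC(C)=O
Why: Enol acetylation of the aldehyde turns C2 into an enol ester nucleophile for the ring closure and does not involve the C3 stereocentre.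

Step 2
Reactants: 2 (3S)-3,7-dimethylocta-1,6-dien-1-yl acetate
Product: 3 (6S)-2,2,6-trimethylcyclohexane-1-carbaldehyde (dihydrocyclocitral, C1 epimers, trans expected as main isomer)
Conditions: 85% H3PO4, toluene, 90 °C
Reagents that add atoms: none
Why: Cation–olefin cyclisation: protonation of the trisubstituted alkene gives the tertiary cation, the enol acetate carbon closes the six-membered ring onto it, and hydrolysis of the acyl oxocarbenium ion gives the aldehyde with the citronellal methyl stereocentre retained as C6.

Step 3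
Reactants: 3 (6S)-2,2,6-trimethylcyclohexane-1-carbaldehyde
Product: 5 (E)-[(6S)-2,2,6-trimethylcyclohexylidene]methyl trifluoromethanesulfonate, via potassium enolate 4 (not isolated)
Conditions: KH, THF, 0 °C → rt; PhNTf2, −78 °C → rt
Reagents that add atoms: N-phenylbis(trifluoromethanesulfonimide), O=S(=O)(N(c1ccccc1)S(=O)(=O)C(F)(F)F)C(F)(F)F
Why: Enolisation of the α-branched aldehyde and O-triflation of the enolate (enol triflate synthesis) should place oxygen cis to the CHMe carbon, because the quaternary CMe2 carbon crowds the other side, and this sets the 6'E exocyclic alkene.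

Step 4
Reactants: 6 1,4-bis(trimethylsilyl)buta-1,3-diyne
Product: 7 buta-1,3-diyn-1-yl(trimethyl)silane
Conditions: MeLi·LiBr (1.0 equiv), Et2O, rt; aq NH4Cl
Reagents that add atoms: none
Why: One equivalent of methyllithium cleaves one alkynyl C–Si bond (silicon–lithium exchange) and protonation on work-up frees one terminal alkyne.

Step 5
Reactants: 7 buta-1,3-diyn-1-yl(trimethyl)silane; 5 (E)-[(6S)-2,2,6-trimethylcyclohexylidene]methyl trifluoromethanesulfonate
Product: 9 trimethyl{(3E,5E)-3-methyl-5-[(6S)-2,2,6-trimethylcyclohexylidene]pent-3-en-1-yn-1-yl}silane, via alkenylalane 8 (not isolated)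
Conditions: Me3Al, Cp2ZrCl2, (CH2Cl)2, rt; volatiles removed; 5, Pd(PPh3)4 (5 mol %), ZnCl2, THF, rt
Reagents that add atoms: trimethylaluminium, C[Al](C)C
Why: Zirconium-catalysed methylalumination adds Me and Al syn across the terminal alkyne with Me on the internal carbon, and Pd/Zn-catalysed Negishi coupling of the alkenylalane with the enol triflate forms C7'–C8' with retention at both alkenes (8'E).

Step 6
Reactants: 9 trimethyl{(3E,5E)-3-methyl-5-[(6S)-2,2,6-trimethylcyclohexylidene]pent-3-en-1-yn-1-yl}silane
Product: 10 (3E,5E)-3-methyl-5-[(6S)-2,2,6-trimethylcyclohexylidene]pent-3-en-1-yne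
Conditions: K2CO3, MeOH, rt
Reagents that add atoms: none
Why: Methanolysis of the alkynyl C–Si bond frees the terminal alkyne under conditions that leave the diene and the allylic C5' centre untouched.

Step 7
Reactants: 10 (3E,5E)-3-methyl-5-[(6S)-2,2,6-trimethylcyclohexylidene]pent-3-en-1-yne
Product: 11 4,4,5,5-tetramethyl-2-{(1E,3E,5E)-3-methyl-5-[(6S)-2,2,6-trimethylcyclohexylidene]penta-1,3-dien-1-yl}-1,3,2-dioxaborolane
Conditions: HBpin, Cp2Zr(H)Cl (10 mol %), Et3N (10 mol %), CH2Cl2, rt → 40 °C
Reagents that add atoms: pinacolborane, [H]B1OC(C)(C)C(C)(C)O1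
Why: Zirconocene hydride-catalysed syn hydroboration of the terminal alkyne puts boron on the terminal carbon and should give the 10'E alkenylboronate, the more substituted alkenes being inert.

Step 8
Reactants: 12 β-ionone
Product: 13 (1E)-3-methyl-1-(2,6,6-trimethylcyclohex-1-en-1-yl)penta-1,4-dien-3-ol (vinyl-β-ionol, racemic)
Conditions: CH2=CHMgBr, THF, 0 °C; aq NH4Cl
Reagents that add atoms: vinylmagnesium bromide, C=C[Mg]Br
Why: Grignard 1,2-addition to the ketone, whose β-carbon is too hindered for conjugate addition.

Step 9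
Reactants: 13 vinyl-β-ionol
Product: 14 [(2E,4E)-3-methyl-5-(2,6,6-trimethylcyclohex-1-en-1-yl)penta-2,4-dien-1-yl]triphenylphosphonium bromide
Conditions: PPh3·HBr, MeOH, rt
Reagents that add atoms: triphenylphosphine hydrobromide, [Br-].c1ccc([PH+](c2ccccc2)c2ccccc2)cc1
Why: Acid ionises the tertiary bis-allylic alcohol and triphenylphosphine captures the pentadienyl cation at its unhindered primary end (allylic transposition) to give the conjugated Wittig salt.

Step 10
Reactants: 14 C15 phosphonium bromide; 15 (2E,4E,6E)-2,7-dimethylocta-2,4,6-trienedial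
Product: 17 (2E,4E,6E,8E,10E,12E)-2,7,11-trimethyl-13-(2,6,6-trimethylcyclohex-1-en-1-yl)trideca-2,4,6,8,10,12-hexaenal (β-apo-12'-carotenal), via phosphonium ylide 16 (not isolated)
Conditions: 15 (3 equiv), NaOMe, MeOH–CH2Cl2, 0 °C → rt; then heptane, reflux
Reagents that add atoms: none
Why: Wittig olefination of one formyl group of the dial, used in excess, forms C11=C12, and heating should convert the unhindered 11Z isomer into the all-E polyenal.

Step 11
Reactants: 17 β-apo-12'-carotenal; 11 C15 alkenylboronate
Product: 20 (5'S,6E,6'E)-4,5'-retro-β,β-carotene, via potassium retro-polyenolate 18 (not isolated), via retro-enol triflate 19 (not isolated)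
Conditions: t-BuOK (1.1 equiv), THF–DMPU, −78 → −40 °C; PhNTf2, −78 → 0 °C; then 11, Pd(OAc)2/SPhos (5/10 mol %), 3 M aq K3PO4, rt, Ar, dark
Reagents that add atoms: none
Why: Proposed new method: t-BuOK should remove a proton from the C4 methylene of ring A, the C–H that is allylic to C5=C6 and vinylogously α to the C12' carbonyl through seven chain double bonds, so that all eight π bonds move by one position and the retro-polyenolate 18 forms; O-sulfonylation by PhNTf2 fixes this pattern as the C12' enol triflate 19, and Pd(0) oxidative addition into its C–O bond, transmetalation with boronate 11 and reductive elimination make the C11'–C12' bond with retention at both alkenes. The closest known reaction types are the C4 deprotonation of retinoate esters to retro-polyenolates, the γ-deprotonation/O-triflation of enals to dienyl triflates and one-pot enol triflation/Suzuki–Miyaura coupling; new is the enolisation of an apocarotenal through eight conjugated π bonds with trapping at oxygen. No ring is closed and no stereocentre is formed, and C5' of 11 is not at risk because the alkoxide is consumed by PhNTf2 before 11 is added. The step needs site selectivity for C4–H over the C18, C19 and C20 methyl groups, which the formation of the longest linearly conjugated enolate with an endocyclic trisubstituted C4=C5 bond and the π-aligned axial C4–H should secure under the alkoxide conditions, and O- rather than C-sulfonylation, which is the normal course with PhNTf2. The new double bonds should be E because they arise from the s-trans single bonds of the all-E aldehyde (13'E with O anti to C14'), and 6E because a planar 6Z retro ring would press the in-plane C5 methyl against H8.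

**Compound list**

1 | (S)-citronellal, (3S)-3,7-dimethyloct-6-enal | O=CC[C@@H](C)CCC=C(C)C | starting material
2 | (3S)-3,7-dimethylocta-1,6-dien-1-yl acetate (E/Z mixture) | CC(=O)OC=C[C@@H](C)CCC=C(C)C | intermediate
3 | (6S)-2,2,6-trimethylcyclohexane-1-carbaldehyde (C1 epimers) | O=CC1[C@@H](C)CCCC1(C)C | intermediate
4 | potassium (E)-[(6S)-2,2,6-trimethylcyclohexylidene]methanolate | [K+].[O-]/C=C1\[C@@H](C)CCCC1(C)C | intermediate (not isolated)
5 | (E)-[(6S)-2,2,6-trimethylcyclohexylidene]methyl trifluoromethanesulfonate | O=S(=O)(O/C=C1\[C@@H](C)CCCC1(C)C)C(F)(F)F | intermediate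
6 | 1,4-bis(trimethylsilyl)buta-1,3-diyne | C[Si](C)(C)C#CC#C[Si](C)(C)C | starting material
7 | buta-1,3-diyn-1-yl(trimethyl)silane | C#CC#C[Si](C)(C)C | intermediate
8 | dimethyl[(1E)-2-methyl-4-(trimethylsilyl)but-1-en-3-yn-1-yl]alane | C[Al](C)/C=C(C)/C#C[Si](C)(C)C | intermediate (not isolated)
9 | trimethyl{(3E,5E)-3-methyl-5-[(6S)-2,2,6-trimethylcyclohexylidene]pent-3-en-1-yn-1-yl}silane | C[Si](C)(C)C#C/C(C)=C/C=C1\[C@@H](C)CCCC1(C)C | intermediate
10 | (3E,5E)-3-methyl-5-[(6S)-2,2,6-trimethylcyclohexylidene]pent-3-en-1-yne | C#C/C(C)=C/C=C1\[C@@H](C)CCCC1(C)C | intermediate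
11 | 4,4,5,5-tetramethyl-2-{(1E,3E,5E)-3-methyl-5-[(6S)-2,2,6-trimethylcyclohexylidene]penta-1,3-dien-1-yl}-1,3,2-dioxaborolane | CC1(C)OB(/C=C/C(C)=C/C=C2\[C@@H](C)CCCC2(C)C)OC1(C)C | intermediate
12 | β-ionone, (3E)-4-(2,6,6-trimethylcyclohex-1-en-1-yl)but-3-en-2-one | CC(=O)/C=C/C1=C(C)CCCC1(C)C | starting material
13 | vinyl-β-ionol, (1E)-3-methyl-1-(2,6,6-trimethylcyclohex-1-en-1-yl)penta-1,4-dien-3-ol (racemic) | C=CC(C)(O)/C=C/C1=C(C)CCCC1(C)C | intermediate
14 | [(2E,4E)-3-methyl-5-(2,6,6-trimethylcyclohex-1-en-1-yl)penta-2,4-dien-1-yl]triphenylphosphonium bromide | CC1=C(/C=C/C(C)=C/C[P+](c2ccccc2)(c2ccccc2)c2ccccc2)C(C)(C)CCC1.[Br-] | intermediate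
15 | (2E,4E,6E)-2,7-dimethylocta-2,4,6-trienedial | O=C/C(C)=C/C=C/C=C(C)/C=O | starting material
16 | [(2E,4E)-3-methyl-5-(2,6,6-trimethylcyclohex-1-en-1-yl)penta-2,4-dien-1-ylidene]triphenylphosphorane | CC1=C(/C=C/C(C)=C/C=P(c2ccccc2)(c2ccccc2)c2ccccc2)C(C)(C)CCC1 | intermediate (not isolated)
17 | β-apo-12'-carotenal, (2E,4E,6E,8E,10E,12E)-2,7,11-trimethyl-13-(2,6,6-trimethylcyclohex-1-en-1-yl)trideca-2,4,6,8,10,12-hexaenal | CC1=C(/C=C/C(C)=C/C=C/C(C)=C/C=C/C=C(C)/C=O)C(C)(C)CCC1 | intermediate
18 | potassium (1E,3E,5E,7E,9E,11E,13E)-2,7,11-trimethyl-13-(2,6,6-trimethylcyclohex-2-en-1-ylidene)trideca-1,3,5,7,9,11-hexaen-1-olate | CC1=CCCC(C)(C)\C1=C/C=C(C)/C=C/C=C(C)/C=C/C=C/C(C)=C/[O-].[K+] | intermediate (not isolated)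
19 | (1E,3E,5E,7E,9E,11E,13E)-2,7,11-trimethyl-13-(2,6,6-trimethylcyclohex-2-en-1-ylidene)trideca-1,3,5,7,9,11-hexaen-1-yl trifluoromethanesulfonate | CC1=CCCC(C)(C)\C1=C/C=C(C)/C=C/C=C(C)/C=C/C=C/C(C)=C/OS(=O)(=O)C(F)(F)F | intermediate (not isolated)
20 | (5'S,6E,6'E)-4,5'-retro-β,β-carotene (all chain double bonds E) | CC1=CCCC(C)(C)\C1=C/C=C(C)/C=C/C=C(C)/C=C/C=C/C(C)=C/C=C/C(C)=C/C=C1\[C@@H](C)CCCC1(C)C | target

**Count and risks**

Total steps: 11. Longest linear sequence: 7 (steps 1, 2, 3, 5, 6, 7, 11).

Steps most likely to fail: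

1. Step 11 (proposed new method). The base may remove a proton from a chain or ring methyl group instead of C4 and give cross-conjugated enolates. The aldehyde may also be consumed by alkoxide addition or aldol reaction, and the 6E/6Z geometry may scramble in the delocalised anion. The fallback uses known chemistry and sets out from alkyne 10 and aldehyde 17. Hydrozirconation of 10 with Cp2Zr(H)Cl, transmetalation to zinc with Me2Zn and 1,2-addition to 17 should give (2E,4E,7E,9E,11E,13E,15E,17E)-3,7,12,16-tetramethyl-1-[(6S)-2,2,6-trimethylcyclohexylidene]-18-(2,6,6-trimethylcyclohex-1-en-1-yl)octadeca-2,4,7,9,11,13,15,17-octaen-6-ol F1 (both carbinol epimers), in which the C11'–C12' bond is already in place. Dehydration of F1 in the manner of the retinol to anhydroretinol conversion (catalytic anhydrous HCl in ethanol, −20 °C) should remove the C12' hydroxyl together with a C4 proton and bring the route back at 20. Loss of the C5' proton from the same cation has to be watched.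

2. Step 5. A methyl group may be transferred from residual alane in place of the alkenyl group. Oxidative addition at the hindered exocyclic triflate may also be so slow that the alane decays first. The fallback reverses the polarity and sets out from 8 and 5. Iodinolysis of alane 8 with I2 should give the isolable (E)-(4-iodo-3-methylbut-3-en-1-yn-1-yl)trimethylsilane F2. Miyaura borylation of 5 (B2pin2, PdCl2(PPh3)2, KOPh) should give 4,4,5,5-tetramethyl-2-{(E)-[(6S)-2,2,6-trimethylcyclohexylidene]methyl}-1,3,2-dioxaborolane F3. Suzuki–Miyaura coupling of F3 with F2 (Pd(PPh3)4, aq K3PO4, THF) comes back to the route at 9.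

3. Step 3. Enolisation of the hindered aldehyde may be incomplete, with aldol or Tishchenko reactions competing, and O-sulfonylation may give poor geometric selectivity at the exocyclic alkene. The fallback sets out from 3. Condensation with excess hydrazine hydrate should give (6S)-2,2,6-trimethylcyclohexane-1-carbaldehyde hydrazone F4. Barton vinyl iodide synthesis (I2, tetramethylguanidine, THF, then DBU) should give (E)-1-(iodomethylidene)-(6S)-2,2,6-trimethylcyclohexane F5, whose geometric isomers can be separated or equilibrated. F5 takes the place of 5 in the coupling of step 5, and the route is rejoined at 9.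

**Further compounds**

F1 | step 11 | (2E,4E,7E,9E,11E,13E,15E,17E)-3,7,12,16-tetramethyl-1-[(6S)-2,2,6-trimethylcyclohexylidene]-18-(2,6,6-trimethylcyclohex-1-en-1-yl)octadeca-2,4,7,9,11,13,15,17-octaen-6-ol (6RS) | CC1=C(/C=C/C(C)=C/C=C/C(C)=C/C=C/C=C(C)/C(O)/C=C/C(C)=C/C=C2\[C@@H](C)CCCC2(C)C)C(C)(C)CCC1
F2 | step 5 | (E)-(4-iodo-3-methylbut-3-en-1-yn-1-yl)trimethylsilane | C[Si](C)(C)C#C/C(C)=C/I
F3 | step 5 | 4,4,5,5-tetramethyl-2-{(E)-[(6S)-2,2,6-trimethylcyclohexylidene]methyl}-1,3,2-dioxaborolane | CC1(C)OB(/C=C2\[C@@H](C)CCCC2(C)C)OC1(C)C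
F4 | step 3 | (6S)-2,2,6-trimethylcyclohexane-1-carbaldehyde hydrazone | NN=CC1[C@@H](C)CCCC1(C)C
F5 | step 3 | (E)-1-(iodomethylidene)-(6S)-2,2,6-trimethylcyclohexane | I/C=C1\[C@@H](C)CCCC1(C)C
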